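## The problem

Compound 36 is a longipinane diester. Its core is a cyclobutane (ring A: C4, C5, C11, C10) bridged twice across opposite corners and on opposite faces: C4 and C11 carry the three-carbon ketone bridge of ring B (C1 ketone, C2, C3 with methyl), and C5 and C10 carry the four-carbon bridge of ring C (C6 gem-dimethyl, C7, C8, C9). Seven stereocentres must be set: the four ring A carbons (C10 quaternary), C3, and the ester-bearing C7 and C9, which are trans to each other. C6 and C10 make every bond to C5, C7 and C9 neopentylic. Once both bridges exist the cage fixes the ring A centres, and the C10 methyl covers one face of ring B, so C3 can be set from the cage. Ring C looks almost the same from above and below, so C7 and C9 need reagent control or delivery from a group already in place. The angelates isomerise to tiglates under base, nucleophilic catalysis or heat and must come last; the cyclobutane forbids cationic chemistry at attached carbons; the C1 ketone makes C11 epimerisable, which is harmless in the closed cage and useful before ring B closes. The enabling feature is that C1 is α to C11 while C10 is allylic and quaternary once C8=C9 is an alkene: C1(=O)–C11–C10–C9=C8 is a Claisen retron spanning the ring A bond C10–C11, so that bond can be made by a [3,3] shift of a ketene acetal tied to C8 through oxygen. The catch is geometric: the tether holds C1 on the ring C face of ring A, whereas ring B needs it on the other face, so the route must use the carboxyl where the rearrangement leaves it and invert C11 afterwards.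

## Retrosynthesis

**Ester C–O bonds.** 36 is cut at both ester bonds, through monoester 35, to diol ketone 33 and two equivalents of angelic acid 34. The two esters are identical, so the hydroxyls need no differentiation, and acylating last keeps the Z-enoates away from bases and organometallics. The forward step must acylate two hindered secondary alcohols in turn without Z to E isomerisation.

**C3–CH3.** 33 goes back to enone 32 by conjugate addition of methyl. Carrying the methyl through and reducing a C2=C3 alkene would deliver hydrogen from the open face and give the wrong C3 epimer; delivering methyl from that face gives the right one. The precursor has one stereocentre fewer.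

**C2–C3 (ring B) and the C11 inversion.** 32 is opened to keto aldehyde 28 by a retro-aldol condensation. Closing ring B by acylating an alkenyl group on C4 with a C1 acid chloride needs C1 cis to C3 from the start and passes a cation next to the cyclobutane. The aldol runs under conditions that enolise the C1 ketone, so C11 equilibrates and only the epimer that can close is consumed. The forward reaction needs C11 enolisation to outrun intermolecular aldol chemistry.

**C1–C2 and C9–O.** 28 is traced through hemiketal 27 and lactones 26, 25 and 24 to the unsaturated acid 23: C2 comes from methyllithium on a lactone carbonyl, and the lactone from iodolactonisation of the C1 carboxyl onto C8=C9. The neighbouring option, epoxidation anti to a bulky C7 ether followed by hydride opening, rests on steric bias in a nearly symmetric ring and needs ketone protection. Here the endo carboxyl can reach C9 from one face only. The forward steps need 5-exo attack at a neopentyl carbon, then deiodination and debenzylation.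

**C10–C11 (key).** 23 is cut at the ring A bond to bridged lactone 19. This removes the four-membered ring and one quaternary centre and leaves a cycloheptene with a lactone bridge. A [2+2] construction would have to control four contiguous ring A centres intermolecularly. The forward reaction needs enolisation, O-silylation and a boat [3,3] shift.

**Lactone C–O and oxidation level.** 19 comes from dihydroxy acid 17, which comes from MOM ether 16 and diol 15. Only the C8 hydroxyl is cis to the C5 side chain, so the C7 hydroxyl needs no protection for the closure.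

**C9=C10 (ring C).** 15 is opened to diene 14 by ring-closing metathesis. Closing ring C at C7–C8 or C8–C9 by carbonyl addition would create a stereocentre in the ring-forming step; metathesis creates none. The precursor is acyclic with four stereocentres.

**C10=CH2 and C7–C8.** 14 comes from ketone 13 and that from lactone 12, whose carbonyl is C10: methyllithium then methylenation give the isopropenyl group and release the C1 alcohol. 12 comes from aldehyde 11 by syn-alkoxyallylboration, which sets C7 and C8 by reagent control. The lactone masks C1 and C10 while C7 is elaborated.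

**C4–C3 and the C7 oxidation level.** 11 comes from thioester 10, and 10 from lactone 9 by enolate alkylation. The lactone ring contains C10 and C11, and in that ring the required C4/C5 relationship is trans, which is what alkylation anti to the C5 substituent gives. An open-chain enolate would be expected to give the other diastereomer, and a lactone through the C3 oxygen would need the cis isomer. C7 is carried as a thioester so it can be reduced next to the lactone.

**C5–C6.** 9 comes from lactol 8, and 8 from enal 6 and ketene S,O-acetal 4. The bond between a tertiary and a quaternary carbon is best made while C5 is an unhindered acceptor carbon and C6 the nucleophile. A catalytic asymmetric Mukaiyama–Michael addition sets C5, from which C4 follows. 6 comes from aldehyde 5; 4 comes from thioester 3, made from 1 and 2.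

## Roads not taken

Alternative 1: The cut goes through C5–C6 and C9–C10 and removes ring C in one operation from a ring-B-bridged bicyclobutane A2 (central bond C5–C10). In the forward step the tertiary α-keto radical from bromo ynone A3 adds to the hydrogen-bearing bridgehead C5, and the C10 radical closes 7-endo on the ynone terminus to give cage enone A1. Two hindered C–C bonds and the seven-membered ring form at once, strain release drives the step, and the cyclobutane never has to be closed. A1 lacks the C3 methyl and both carbinol centres. C3 needs later enone formation in ring B. The C9 oxygen must be added to a ring whose faces are nearly equivalent while C7 is planar, so nothing directs it. The absolute configuration rests on an enantioenriched A2 whose chirality lies only in the ketal position. In step count to the carbon skeleton this road is better than the chosen plan, which spends fourteen steps before ring A exists. The chosen plan sets against it that C5, C7 and C8 come from catalyst or reagent control, C4, C10 and C3 from neighbours, and C9 by intramolecular delivery, so no centre depends on a facial bias of ring C.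

Alternative 2: The cut is C7–C8 together with both oxygen functions, leading to seco keto aldehyde A5 (rings A and B as the ketal, acetyl on C10, formyl on C6). In the forward step the lithium enolate of the acetyl group adds to the aldehyde and closes ring C; the aldolate adds to (Z)-2-methylbut-2-enal A6 and hydride shifts to C9, giving mono-angelate A4 with the anti diol. Ring closure, the anti 1,3-relationship and one ester come in a single step, and the cyclic hydride transfer ties C9 to C7. For the diol this is better than steps 16, 17 and half of 23 here. C7 itself is set in a reversible aldol on a neopentyl aldehyde with only the cage to choose the face. A6 is enolisable, isomerises easily and can react directly with the enolate. A5 already contains ring A with all four stereocentres, so the hardest part of the molecule is left unsolved. As an endgame this road is as good or better; the chosen plan sets against it a worked-out route to the cage, and its iodolactonisation reaches the same anti diol from a centre the key step provides anyway.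

Alternative 3: The cut is C3–C4, with ring B last, from keto acid A8, a ring-C-fused bicyclobutane (central bond C4–C11) carrying the γ-keto acid chain on C11. In the forward step photoredox decarboxylation gives the C3 radical, which attacks the distal bridgehead C4; the central bond breaks and the C11 α-keto radical is reduced and protonated to bis-silyl ether A7. Ring B closes at the right oxidation level, C11 has no choice in the closed cage, and the diol is already in place. In operations this beats steps 19 to 22 here and needs no C11 inversion. A8 is more strained than the target and must be made as one stereoisomer with the C7/C9 diol already set. C3 comes from a secondary radical whose methyl orientation depends on the conformation of the closing ring. The chosen plan sets against this an unstrained precursor (19 has no small ring), C3 by cuprate addition under the C10 methyl, and strain built in one closed-shell step paid for by carboxylate formation.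

Key step: step 15

Assumption: the sense of induction in steps 4 and 8 is assigned from the accepted models of the imidazolidinone iminium ion and of isopinocampheyl allylboranes; the mirror-image catalyst or borane would be used if the first adduct required it.
Assumption: 13 is drawn as the open hydroxy ketone although it should rest mainly as cyclic hemiketals; 27 and 28 are drawn as the hemiketal with the C9 oxygen.
Assumption: in step 23 the first angeloyl group is drawn on the C9 oxygen (35); the order of the two acylations has no bearing on the product.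
Locants C1–C11 in names and descriptors of compounds 24–36 follow the numbering defined in the first section.

## Route

Step 1
Reactants: 1 isobutyryl chloride; 2 ethanethiol
Product: 3 S-ethyl 2-methylpropanethioate
Conditions: Et3N, CH2Cl2, 0 → 23 °C
Reagents that add atoms: none
Why: Acylation of the thiol by the acid chloride (thioesterification) with the amine as HCl scavenger; no stereocentre is involved.

Step 2
Reactants: 3 S-ethyl 2-methylpropanethioate
Product: 4 [1-(ethylsulfanyl)-2-methylprop-1-en-1-yl]oxy(trimethyl)silane
Conditions: LiN(iPr)2, THF, −78 °C; Me3SiCl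
Reagents that add atoms: chlorotrimethylsilane, C[Si](C)(C)Cl
Why: Deprotonation at the single α-CH and O-silylation of the thioester enolate (silyl ketene acetal formation); the ketene S,O-acetal is tetrasubstituted, so no enolate geometry has to be controlled.

Step 3
Reactants: 5 3-[(tert-butyldimethylsilyl)oxy]propanal
Product: 6 (E)-5-[(tert-butyldimethylsilyl)oxy]pent-2-enal
Conditions: Ph3P=CHCHO, PhMe, 80 °C
Reagents that add atoms: (triphenylphosphoranylidene)acetaldehyde, O=CC=P(c1ccccc1)(c1ccccc1)c1ccccc1
Why: Wittig olefination with the stabilised formylmethylene ylide adds C4 and C10 and should give the E-enal, as stabilised ylides do.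

Step 4
Reactants: 6 (E)-5-[(tert-butyldimethylsilyl)oxy]pent-2-enal; 4 [1-(ethylsulfanyl)-2-methylprop-1-en-1-yl]oxy(trimethyl)silane
Product: 8 S-ethyl 2-[(4R)-2-hydroxyoxan-4-yl]-2-methylpropanethioate (lactol; both anomers), via aldehyde adduct 7 (not isolated)
Conditions: (2S,5S)-5-benzyl-2-tert-butyl-3-methylimidazolidin-4-one·CF3CO2H (20 mol %), CH2Cl2, H2O (2 equiv), −55 °C; then 1 M HCl, THF, 23 °C
Reagents that add atoms: none
Why: Organocatalytic Mukaiyama–Michael addition: the enal reacts as its E-iminium ion, whose benzyl group shields one face of C5, so the ketene S,O-acetal should add to the open face and set C5 (R) by catalyst control, as in additions of silyl ketene thioacetals to crotonaldehyde-type enals; the acidic work-up removes the silyl ether and the freed alcohol closes the six-membered lactol.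

Step 5
Reactants: 8 S-ethyl 2-[(4R)-2-hydroxyoxan-4-yl]-2-methylpropanethioate
Product: 9 S-ethyl 2-methyl-2-[(4R)-2-oxooxan-4-yl]propanethioate
Conditions: TEMPO (10 mol %), PhI(OAc)2, CH2Cl2, 23 °C
Reagents that add atoms: none
Why: Oxoammonium (TEMPO) oxidation of a lactol to the lactone with PhI(OAc)2 as terminal oxidant; the hindered thioester is inert.

Step 6
Reactants: 9 S-ethyl 2-methyl-2-[(4R)-2-oxooxan-4-yl]propanethioate
Product: 10 S-ethyl 2-{(3R,4R)-3-[(benzyloxy)methyl]-2-oxooxan-4-yl}-2-methylpropanethioate
Conditions: LiN(iPr)2, THF, −78 °C; BnOCH2Cl, −78 → −40 °C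
Reagents that add atoms: benzyl chloromethyl ether, ClCOCc1ccccc1
Why: Alkylation of the δ-lactone lithium enolate; the electrophile enters anti to the bulky tertiary substituent on the neighbouring C5 and sets C4 trans to it, which is the relationship that becomes cis on ring C because this ring runs through C10 and C11.

Step 7
Reactants: 10 S-ethyl 2-{(3R,4R)-3-[(benzyloxy)methyl]-2-oxooxan-4-yl}-2-methylpropanethioate
Product: 11 2-{(3R,4R)-3-[(benzyloxy)methyl]-2-oxooxan-4-yl}-2-methylpropanal
Conditions: Et3SiH, Pd/C (5 mol %), acetone, 23 °C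
Reagents that add atoms: none
Why: Fukuyama reduction (palladium-catalysed hydrosilane reduction of a thioester) stops at the aldehyde and leaves the lactone and the benzyl ether untouched, which is why C7 was carried as a thioester.

Step 8
Reactants: 11 2-{(3R,4R)-3-[(benzyloxy)methyl]-2-oxooxan-4-yl}-2-methylpropanal
Product: 12 (3R,4R)-3-[(benzyloxy)methyl]-4-[(3S,4S)-3-hydroxy-4-(methoxymethoxy)-2-methylhex-5-en-2-yl]oxan-2-one
Conditions: CH2=CHCH2OCH2OMe, s-BuLi, THF, −78 °C; (+)-Ipc2BOMe; BF3·OEt2; then 11, −78 °C; NaBO3·4H2O, THF–H2O, 23 °C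
Reagents that add atoms: 3-(methoxymethoxy)prop-1-ene, C=CCOCOC
Why: Brown syn-alkoxyallylboration: the (Z)-γ-alkoxyallylborane reacts through a chair six-membered transition state, which gives the syn relationship of the C7 hydroxyl and the C8 ether, and the isopinocampheyl groups choose the aldehyde face (reagent control, C7 S and C8 S; the quaternary α-carbon exerts no bias).

Step 9
Reactants: 12 (3R,4R)-3-[(benzyloxy)methyl]-4-[(3S,4S)-3-hydroxy-4-(methoxymethoxy)-2-methylhex-5-en-2-yl]oxan-2-one
Product: 13 (3R,4R,6S,7S)-3-[(benzyloxy)methyl]-6-hydroxy-4-(2-hydroxyethyl)-7-(methoxymethoxy)-5,5-dimethylnon-8-en-2-one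
Conditions: MeLi (2.5 equiv), THF, −78 °C; aq. NH4Cl
Reagents that add atoms: methyllithium, [Li]C
Why: Addition of methyllithium to the δ-lactone stops after one equivalent because the tetrahedral lithium hemiketal alkoxide survives at −78 °C and collapses to the methyl ketone only on quenching; the C7 alkoxide merely consumes base, and if it transacylates both lactones lead to the same ketone.

Step 10
Reactants: 13 (3R,4R,6S,7S)-3-[(benzyloxy)methyl]-6-hydroxy-4-(2-hydroxyethyl)-7-(methoxymethoxy)-5,5-dimethylnon-8-en-2-one
Product: 14 (3R,4S)-4-[(benzyloxy)methyl]-3-[(3S,4S)-3-hydroxy-4-(methoxymethoxy)-2-methylhex-5-en-2-yl]-5-methylhex-5-en-1-ol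
Conditions: Ph3PCH3Br, KN(SiMe3)2, THF, 0 → 23 °C
Reagents that add atoms: methyltriphenylphosphonium bromide, C[P+](c1ccccc1)(c1ccccc1)c1ccccc1.[Br-]
Why: Wittig methylenation of the ketone tautomer turns C10 into the isopropenyl group; the reaction is run cold to limit enolisation at C4.

Step 11
Reactants: 14 (3R,4S)-4-[(benzyloxy)methyl]-3-[(3S,4S)-3-hydroxy-4-(methoxymethoxy)-2-methylhex-5-en-2-yl]-5-methylhex-5-en-1-ol
Product: 15 2-{(1R,2S,5S,6S)-2-[(benzyloxy)methyl]-6-hydroxy-5-(methoxymethoxy)-3,7,7-trimethylcyclohept-3-en-1-yl}ethan-1-ol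
Conditions: RuCl2(=CHPh)(PCy3)(H2IMes) (second-generation Grubbs catalyst, 5 mol %), CH2Cl2 (2 mM), 40 °C
Reagents that add atoms: none
Why: Ring-closing metathesis between the monosubstituted C8 vinyl group (initiation site) and the 1,1-disubstituted isopropenyl group closes ring C as the trisubstituted C9=C10 cycloheptene; the C6 gem-dimethyl group favours the folded conformer and loss of ethene drives the reaction.

Step 12
Reactants: 15 2-{(1R,2S,5S,6S)-2-[(benzyloxy)methyl]-6-hydroxy-5-(methoxymethoxy)-3,7,7-trimethylcyclohept-3-en-1-yl}ethan-1-ol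
Product: 16 2-{(1R,2S,5S,6S)-2-[(benzyloxy)methyl]-6-hydroxy-5-(methoxymethoxy)-3,7,7-trimethylcyclohept-3-en-1-yl}acetic acid
Conditions: TEMPO (20 mol %), PhI(OAc)2 (2.5 equiv), MeCN–H2O (1:1), 23 °C
Reagents that add atoms: water, O
Why: Oxoammonium oxidation in aqueous acetonitrile takes the primary alcohol through the aldehyde hydrate to the acid, while the neopentyl secondary C7 alcohol reacts far more slowly.

Step 13
Reactants: 16 2-{(1R,2S,5S,6S)-2-[(benzyloxy)methyl]-6-hydroxy-5-(methoxymethoxy)-3,7,7-trimethylcyclohept-3-en-1-yl}acetic acid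
Product: 17 2-{(1R,2S,5S,6S)-2-[(benzyloxy)methyl]-5,6-dihydroxy-3,7,7-trimethylcyclohept-3-en-1-yl}acetic acid
Conditions: ZnBr2, n-PrSH, CH2Cl2, 0 °C
Reagents that add atoms: none
Why: Lewis-acid-assisted cleavage of the MOM acetal with a thiol as trap for the methoxymethyl cation; the O–CH2–O unit is broken, not the allylic C8–O bond, and the thiol prevents capture by the neighbouring C7 hydroxyl.

Step 14
Reactants: 17 2-{(1R,2S,5S,6S)-2-[(benzyloxy)methyl]-5,6-dihydroxy-3,7,7-trimethylcyclohept-3-en-1-yl}acetic acid
Product: 19 (1S,5R,6S,9S)-6-[(benzyloxy)methyl]-9-hydroxy-7,10,10-trimethyl-2-oxabicyclo[3.3.2]dec-7-en-3-one, via mixed anhydride 18 (not isolated)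
Conditions: 2,4,6-Cl3C6H2COCl, Et3N, THF, 23 °C; then DMAP, PhMe (1 mM), 80 °C
Reagents that add atoms: none
Why: Yamaguchi lactonisation through the mixed anhydride at high dilution; of the two hydroxyls only the one on C8 is cis to the C5 acetic acid chain, so only the seven-membered bridged lactone can close intramolecularly.

Step 15
Reactants: 19 (1S,5R,6S,9S)-6-[(benzyloxy)methyl]-9-hydroxy-7,10,10-trimethyl-2-oxabicyclo[3.3.2]dec-7-en-3-one
Product: 23 (1R,4R,6S,7S,8S)-8-[(benzyloxy)methyl]-4-hydroxy-1,5,5-trimethylbicyclo[4.1.1]oct-2-ene-7-carboxylic acid, via O-silyl lactone 20 (not isolated), via silyl ketene acetal 21 (not isolated), via bis-silylated acid 22 (not isolated)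
Conditions: Me3SiCl, Et3N, THF, 0 °C; LiN(iPr)2, Me3SiCl, −78 °C; then PhMe, 23 → 80 °C; 1 M HCl work-up
Reagents that add atoms: none
Why: The C7 hydroxyl is silylated in the flask, LiN(iPr)2 removes one C11 proton and O-silylation gives the cyclic silyl ketene acetal 21. Its six-atom array C11=C1–O–C8–C9=C10 is held by the bicycle in a boat, and on warming the [3,3] shift forms C10–C11, breaks C8–O and moves the alkene to C8=C9 (Ireland–Claisen rearrangement). The closest known reaction type is the Ireland–Claisen ring contraction of unsaturated medium-ring lactones to cis-2-alkenylcycloalkanecarboxylic acids, cyclobutanes included. Ring A closes as a four-membered ring by suprafacial bonding of the two ends of that array, the eight-membered lactone path contracting to the carbocycle. C10 is controlled by C8: the new bond forms on the face that carried the C8 oxygen (1,3-chirality transfer). C11 is controlled by the tether: C1 must stay on the side of C9 and C6, so the carboxyl ends up over ring C, the epimer opposite to the target, which step 16 uses and step 21 corrects. The step needs O- rather than C-silylation and a driving force against ring strain; the single acidic CH2 with trapping at −78 °C secures the first, and formation of the silyl carboxylate supplies the second.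

Step 16
Reactants: 23 (1R,4R,6S,7S,8S)-8-[(benzyloxy)methyl]-4-hydroxy-1,5,5-trimethylbicyclo[4.1.1]oct-2-ene-7-carboxylic acid
Product: 24 iodolactone (C1 carboxyl closed onto the C9 oxygen; 8-iodo; 7-hydroxy; 4-benzyloxymethyl; 4S,5S,7S,8S,9S,10R,11S)
Conditions: I2, NaHCO3, MeCN, 0 °C, dark
Reagents that add atoms: iodine, II
Why: Iodolactonisation (5-exo, anti addition): the endo carboxylate can reach only C9 and only from the upper face, so it opens the iodonium ion formed on the lower face and sets the C9 oxygen with the target configuration; iodine is left at C8.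

Step 17
Reactants: 24 iodolactone
Product: 25 γ-lactone (C1 to O9; 7-hydroxy; 4-benzyloxymethyl; 4S,5S,7R,9R,10R,11S)
Conditions: n-Bu3SnH, AIBN (cat.), PhH, 80 °C
Reagents that add atoms: none
Why: Radical chain dehalogenation by the tin hydride removes the C8 iodine; hydrogen transfer to the C8 radical should be much faster than acyloxy migration.

Step 18
Reactants: 25 γ-lactone benzyl ether
Product: 26 γ-lactone diol (C1 to O9; 7-hydroxy; 4-hydroxymethyl; 4S,5S,7R,9R,10R,11S)
Conditions: H2 (1 atm), Pd/C, EtOAc, 23 °C
Reagents that add atoms: none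
Why: Hydrogenolysis of the benzyl ether over palladium; with the alkene gone no other group is reducible.

Step 19
Reactants: 26 γ-lactone diol
Product: 27 C1 methyl hemiketal with O9 (7-hydroxy; 4-hydroxymethyl; C1 anomers; 4S,5S,7R,9R,10R,11S)
Conditions: MeLi (3.5 equiv), THF, −78 °C; aq. NH4Cl
Reagents that add atoms: methyllithium, [Li]C
Why: Mono-addition of methyllithium to the γ-lactone (stable tetrahedral intermediate at −78 °C) introduces C2; the product rests as the five-membered hemiketal with the C9 hydroxyl, which shows that the acetyl group is still endo.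

Step 20
Reactants: 27 hemiketal triol
Product: 28 hemiketal aldehyde (C3 formyl on C4; 7-hydroxy; 4S,5S,7R,9R,10R,11S)
Conditions: TEMPO (10 mol %), PhI(OAc)2, CH2Cl2, 23 °C
Reagents that add atoms: none
Why: Oxoammonium oxidation under anhydrous conditions stops at the aldehyde and is selective for the primary C3 alcohol over the hindered secondary C7 alcohol and the tertiary hemiketal.

Step 21
Reactants: 28 hemiketal aldehyde
Product: 32 7,9-dihydroxy tricyclic enone (C1 ketone; C2=C3; no C3 methyl; 4S,5S,7R,9R,10R,11R), via open keto aldehyde 29 (not isolated), via C11 epimer 30 (not isolated), via aldol adduct 31 (not isolated)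
Conditions: NaOMe, MeOH, 0 → 50 °C
Reagents that add atoms: none
Why: Base opens the hemiketal, enolisation of the cyclobutyl methyl ketone interconverts the C11 epimers (as in the cis/trans equilibration of acetylcyclobutanes of the pinonic acid type), and only epimer 30, with acetyl and formyl on the same face of ring A, can undergo the intramolecular aldol addition (6-enolexo-exo-trig) and E1cB dehydration, so C11 is set by the ring that forms; the enolate p orbital is orthogonal to the ring A bonds, which disfavours retro-Michael opening.

Step 22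
Reactants: 32 7,9-dihydroxy tricyclic enone
Product: 33 7,9-dihydroxylongipinan-1-one (3R,4S,5S,7R,9R,10R,11R)
Conditions: CuI, MeLi (Me2CuLi, 5 equiv), Et2O, −40 → 0 °C; aq. NH4Cl
Reagents that add atoms: lithium dimethylcuprate, [Li+].C[Cu-]C
Why: Conjugate addition of the Gilman cuprate to the bicyclo[3.1.1]heptenone; the C10 methyl group covers one face of ring B, so methyl is delivered to C3 from the face of the C5 hydrogen, as in cuprate additions to verbenone-type enones.

Step 23
Reactants: 33 7,9-dihydroxylongipinan-1-one; 34 angelic acid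
Product: 36 7,9-bis(angeloyloxy)longipinan-1-one (CNP0283599.1; 3R,4S,5S,7R,9R,10R,11R), via 9-monoangelate 35 (not isolated)
Conditions: 34 (3 equiv), 2,4,6-Cl3C6H2COCl (3 equiv), Et3N, PhMe, 23 °C; then 33, 80 °C
Reagents that add atoms: angelic acid (second equivalent of 34), C/C=C(/C)C(=O)O
Why: Yamaguchi-type esterification in which each hydroxyl consumes one equivalent of the mixed 2,4,6-trichlorobenzoic anhydride of 34, the alcohol attacking the unhindered angeloyl carbonyl. The C9 hydroxyl, whose quaternary neighbour C10 is a tied-back ring A carbon, should react first to give 35, and the C7 hydroxyl beside the gem-dimethyl carbon is then acylated by the second equivalent, the order being immaterial because both end as the same ester. This base-poor protocol is used for angelates because it avoids the Z to E isomerisation seen with acyl chlorides and nucleophilic catalysts, and no stereocentre changes.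

## Compound list

1 | isobutyryl chloride | CC(C)C(=O)Cl | starting material
2 | ethanethiol | CCS | starting material
3 | S-ethyl 2-methylpropanethioate | CCSC(=O)C(C)C | intermediate
4 | [1-(ethylsulfanyl)-2-methylprop-1-en-1-yl]oxy(trimethyl)silane | CCSC(O[Si](C)(C)C)=C(C)C | intermediate
5 | 3-[(tert-butyldimethylsilyl)oxy]propanal | O=CCCO[Si](C)(C)C(C)(C)C | starting material
6 | (E)-5-[(tert-butyldimethylsilyl)oxy]pent-2-enal | O=C/C=C/CCO[Si](C)(C)C(C)(C)C | intermediate
7 | S-ethyl (3R)-3-{2-[(tert-butyldimethylsilyl)oxy]ethyl}-2,2-dimethyl-5-oxopentanethioate | O=CC[C@@H](CCO[Si](C)(C)C(C)(C)C)C(C)(C)C(=O)SCC | intermediate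
8 | S-ethyl 2-[(4R)-2-hydroxyoxan-4-yl]-2-methylpropanethioate | OC1C[C@@H](CCO1)C(C)(C)C(=O)SCC | intermediate
9 | S-ethyl 2-methyl-2-[(4R)-2-oxooxan-4-yl]propanethioate | O=C1C[C@@H](CCO1)C(C)(C)C(=O)SCC | intermediate
10 | S-ethyl 2-{(3R,4R)-3-[(benzyloxy)methyl]-2-oxooxan-4-yl}-2-methylpropanethioate | O=C1[C@@H](COCc2ccccc2)[C@@H](CCO1)C(C)(C)C(=O)SCC | intermediate
11 | 2-{(3R,4R)-3-[(benzyloxy)methyl]-2-oxooxan-4-yl}-2-methylpropanal | O=C1[C@@H](COCc2ccccc2)[C@@H](CCO1)C(C)(C)C=O | intermediate
12 | (3R,4R)-3-[(benzyloxy)methyl]-4-[(3S,4S)-3-hydroxy-4-(methoxymethoxy)-2-methylhex-5-en-2-yl]oxan-2-one | O=C1[C@@H](COCc2ccccc2)[C@@H](CCO1)C(C)(C)[C@H](O)[C@@H](OCOC)C=C | intermediate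
13 | (3R,4R,6S,7S)-3-[(benzyloxy)methyl]-6-hydroxy-4-(2-hydroxyethyl)-7-(methoxymethoxy)-5,5-dimethylnon-8-en-2-one | CC(=O)[C@@H](COCc1ccccc1)[C@@H](CCO)C(C)(C)[C@H](O)[C@@H](OCOC)C=C | intermediate
14 | (3R,4S)-4-[(benzyloxy)methyl]-3-[(3S,4S)-3-hydroxy-4-(methoxymethoxy)-2-methylhex-5-en-2-yl]-5-methylhex-5-en-1-ol | C=C(C)[C@@H](COCc1ccccc1)[C@@H](CCO)C(C)(C)[C@H](O)[C@@H](OCOC)C=C | intermediate
15 | 2-{(1R,2S,5S,6S)-2-[(benzyloxy)methyl]-6-hydroxy-5-(methoxymethoxy)-3,7,7-trimethylcyclohept-3-en-1-yl}ethan-1-ol | O[C@@H]1[C@@H](OCOC)C=C(C)[C@@H](COCc2ccccc2)[C@@H](CCO)C1(C)C | intermediate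
16 | 2-{(1R,2S,5S,6S)-2-[(benzyloxy)methyl]-6-hydroxy-5-(methoxymethoxy)-3,7,7-trimethylcyclohept-3-en-1-yl}acetic acid | O[C@@H]1[C@@H](OCOC)C=C(C)[C@@H](COCc2ccccc2)[C@@H](CC(=O)O)C1(C)C | intermediate
17 | 2-{(1R,2S,5S,6S)-2-[(benzyloxy)methyl]-5,6-dihydroxy-3,7,7-trimethylcyclohept-3-en-1-yl}acetic acid | O[C@@H]1[C@@H](O)C=C(C)[C@@H](COCc2ccccc2)[C@@H](CC(=O)O)C1(C)C | intermediate
18 | mixed anhydride of 17 with 2,4,6-trichlorobenzoic acid | O[C@@H]1[C@@H](O)C=C(C)[C@@H](COCc2ccccc2)[C@@H](CC(=O)OC(=O)c2c(Cl)cc(Cl)cc2Cl)C1(C)C | intermediate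
19 | (1S,5R,6S,9S)-6-[(benzyloxy)methyl]-9-hydroxy-7,10,10-trimethyl-2-oxabicyclo[3.3.2]dec-7-en-3-one | O[C@@H]1[C@@H]2C=C(C)[C@@H](COCc3ccccc3)[C@@H](CC(=O)O2)C1(C)C | intermediate
20 | 9-O-trimethylsilyl ether of 19 | C[Si](C)(C)O[C@@H]1[C@@H]2C=C(C)[C@@H](COCc3ccccc3)[C@@H](CC(=O)O2)C1(C)C | intermediate
21 | cyclic trimethylsilyl ketene acetal of 20 (C11=C1) | C[Si](C)(C)O[C@@H]1[C@@H]2C=C(C)[C@@H](COCc3ccccc3)[C@@H](C=C(O[Si](C)(C)C)O2)C1(C)C | intermediate
22 | trimethylsilyl ester and 4-O-trimethylsilyl ether of 23 | C[Si](C)(C)O[C@@H]1C=C[C@]2(C)[C@@H](COCc3ccccc3)[C@@H]([C@@H]2C(=O)O[Si](C)(C)C)C1(C)C | intermediate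
23 | (1R,4R,6S,7S,8S)-8-[(benzyloxy)methyl]-4-hydroxy-1,5,5-trimethylbicyclo[4.1.1]oct-2-ene-7-carboxylic acid | O[C@@H]1C=C[C@]2(C)[C@@H](COCc3ccccc3)[C@@H]([C@@H]2C(=O)O)C1(C)C | intermediate
24 | iodolactone: C1 carboxyl closed onto O9, 8-iodo, 7-hydroxy, 4-benzyloxymethyl (4S,5S,7S,8S,9S,10R,11S) | O[C@@H]1[C@H](I)[C@H]2OC(=O)[C@H]3[C@H]([C@H](COCc4ccccc4)[C@@]23C)C1(C)C | intermediate
25 | γ-lactone C1 to O9, 7-hydroxy, 4-benzyloxymethyl (4S,5S,7R,9R,10R,11S) | O[C@@H]1C[C@H]2OC(=O)[C@H]3[C@H]([C@H](COCc4ccccc4)[C@@]23C)C1(C)C | intermediate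
26 | γ-lactone C1 to O9, 7-hydroxy, 4-hydroxymethyl (4S,5S,7R,9R,10R,11S) | O[C@@H]1C[C@H]2OC(=O)[C@H]3[C@H]([C@H](CO)[C@@]23C)C1(C)C | intermediate
27 | C1 methyl hemiketal with O9, 7-hydroxy, 4-hydroxymethyl (4S,5S,7R,9R,10R,11S) | O[C@@H]1C[C@H]2OC(C)(O)[C@H]3[C@H]([C@H](CO)[C@@]23C)C1(C)C | intermediate
28 | C1 methyl hemiketal with O9, 7-hydroxy, 4-formyl (4S,5S,7R,9R,10R,11S) | O[C@@H]1C[C@H]2OC(C)(O)[C@H]3[C@H]([C@H](C=O)[C@@]23C)C1(C)C | intermediate
29 | open keto aldehyde, acetyl endo on C11 (11S) | O[C@@H]1C[C@@H](O)[C@]2(C)[C@@H](C=O)[C@@H]([C@@H]2C(C)=O)C1(C)C | intermediate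
30 | keto aldehyde, acetyl exo on C11 (11R) | O[C@@H]1C[C@@H](O)[C@]2(C)[C@@H](C=O)[C@@H]([C@H]2C(C)=O)C1(C)C | intermediate
31 | aldol adduct, 3-hydroxy ring B ketone (C3 epimers) | O[C@@H]1C[C@@H](O)[C@]2(C)[C@@H]3[C@@H]([C@H]2C(=O)CC3O)C1(C)C | intermediate
32 | 7,9-dihydroxy tricyclic enone, C1 ketone, C2=C3 (4S,5S,7R,9R,10R,11R) | O[C@@H]1C[C@@H](O)[C@]2(C)[C@@H]3[C@@H]([C@H]2C(=O)C=C3)C1(C)C | intermediate
33 | 7,9-dihydroxylongipinan-1-one (3R,4S,5S,7R,9R,10R,11R) | O[C@@H]1C[C@@H](O)[C@]2(C)[C@@H]3[C@@H]([C@H]2C(=O)C[C@H]3C)C1(C)C | intermediate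
34 | angelic acid, (Z)-2-methylbut-2-enoic acid | C/C=C(/C)C(=O)O | starting material
35 | 9-(angeloyloxy)-7-hydroxylongipinan-1-one (3R,4S,5S,7R,9R,10R,11R) | O[C@@H]1C[C@@H](OC(=O)/C(C)=C\C)[C@]2(C)[C@@H]3[C@@H]([C@H]2C(=O)C[C@H]3C)C1(C)C | intermediate
36 | 7,9-bis(angeloyloxy)longipinan-1-one, CNP0283599.1 (3R,4S,5S,7R,9R,10R,11R) | C/C=C(/C)C(=O)O[C@@H]1C[C@@H](OC(=O)/C(C)=C\C)[C@]2(C)[C@@H]3[C@@H]([C@H]2C(=O)C[C@H]3C)C1(C)C | target

## Step count and least certain steps

Total: 23 steps. Longest linear sequence: 22 steps (steps 1, 2 and 4–23 from isobutyryl chloride).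

**Step 15 (key step).** Enolisation or O-silylation of the hindered bridged lactone may be incomplete, the ketene acetal may be C-silylated, or it may fragment before the strained boat is reached. The fallback sets out from 17 and returns at 23; it makes the same C10–C11 bond by an intramolecular SN2′ enolate alkylation. Me3SiCHN2 converts 17 into the methyl ester F1. ClP(O)(OEt)2 and pyridine phosphorylate the allylic C8 hydroxyl to the diethyl phosphate F2, and Et3SiOTf caps the C7 hydroxyl to give the triethylsilyl ether F3. KN(SiMe3)2 then forms the ester enolate, which displaces the phosphate by attack on C10 from the face of its tether and gives the cyclobutane methyl ester F4 as a C11 mixture. LiOH and acidic work-up return 23; the exo ester is recycled by NaOMe equilibration of F4.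

**Step 4.** The tetrasubstituted ketene S,O-acetal may add slowly or with poor facial selectivity, and 1,2-addition to the iminium ion may compete. The fallback sets out from 4 and returns at 9. A Me3SiOTf-catalysed Mukaiyama–Michael addition of 4 to dimethyl glutaconate gives the achiral triester F5. The two unhindered methyl esters are saponified to the diacid F6, and Ac2O closes the glutaric anhydride F7. Alkaloid-mediated methanolysis (quinidine or quinine, whichever gives the R hemiester) desymmetrises C5 and gives the hemiester F8. BH3·SMe2 reduces the free acid, and acid-catalysed lactonisation of the hydroxy ester gives 9.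

**Step 14.** Oligomerisation may outrun closure of the bridged seven-membered lactone because both substituents must turn axial. The fallback sets out from 14 and returns at 19; the lactone is closed before ring C. TEMPO and PhI(OAc)2 in aqueous MeCN give the seco acid F9, and Et3SiOTf followed by mild acid gives the C7 triethylsilyl ether F10. ZnBr2 and n-PrSH free the C8 hydroxyl in F11, and Yamaguchi closure gives the monocyclic seven-membered lactone F12, in which only C8 can react. Ring-closing metathesis then forms C9=C10 across the lactone to give the silyl ether F13, and HF·pyridine gives 19.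

**Step 21.** Inversion at C11 may be too slow relative to intermolecular aldol reactions of the aldehyde, since the substrate rests as a hemiketal. The fallback sets out from 27 and returns at 32; ring B is closed by alkylation. TsCl and pyridine give the primary tosylate F14. KOtBu in tBuOH equilibrates C11, and the methyl ketone enolate displaces the tosylate (6-enolexo-exo-tet) to give the saturated ketone F15. Me3SiOTf and Et3N give the silyl enol ether F16, with the hydroxyls silylated as well. Saegusa–Ito dehydrogenation with Pd(OAc)2 and aqueous acid then gives 32.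

**Step 23.** The second acylation of the two neopentyl-type secondary alcohols may fail to go to completion, and forcing conditions may isomerise the angelate to the tiglate. The fallback sets out from 33 and returns at 36. Esterification of both hydroxyls with 2-[bis(2,2,2-trifluoroethoxy)phosphoryl]propanoic acid (DCC, DMAP) gives the bis(phosphonate) F17. Still–Gennari olefination of both phosphonates with acetaldehyde (KN(SiMe3)2, 18-crown-6, −78 °C) then builds both Z-enoates in place and gives 36.

## Further compounds

F1 | step 15 | methyl 2-{(1R,2S,5S,6S)-2-[(benzyloxy)methyl]-5,6-dihydroxy-3,7,7-trimethylcyclohept-3-en-1-yl}acetate | O[C@@H]1[C@@H](O)C=C(C)[C@@H](COCc2ccccc2)[C@@H](CC(=O)OC)C1(C)C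
F2 | step 15 | C8 diethyl phosphate of F1 | O[C@@H]1[C@@H](OP(=O)(OCC)OCC)C=C(C)[C@@H](COCc2ccccc2)[C@@H](CC(=O)OC)C1(C)C
F3 | step 15 | C7 triethylsilyl ether of F2 | CC[Si](CC)(CC)O[C@@H]1[C@@H](OP(=O)(OCC)OCC)C=C(C)[C@@H](COCc2ccccc2)[C@@H](CC(=O)OC)C1(C)C
F4 | step 15 | methyl ester and 4-O-triethylsilyl ether of 23 (C11 epimers) | CC[Si](CC)(CC)O[C@@H]1C=C[C@]2(C)[C@@H](COCc3ccccc3)[C@@H](C2C(=O)OC)C1(C)C
F5 | step 4 | dimethyl 3-[1-(ethylsulfanyl)-2-methyl-1-oxopropan-2-yl]pentanedioate | COC(=O)CC(CC(=O)OC)C(C)(C)C(=O)SCC
F6 | step 4 | 3-[1-(ethylsulfanyl)-2-methyl-1-oxopropan-2-yl]pentanedioic acid | OC(=O)CC(CC(=O)O)C(C)(C)C(=O)SCC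
F7 | step 4 | S-ethyl 2-(2,6-dioxooxan-4-yl)-2-methylpropanethioate | O=C1CC(CC(=O)O1)C(C)(C)C(=O)SCC
F8 | step 4 | (3R)-3-[1-(ethylsulfanyl)-2-methyl-1-oxopropan-2-yl]-5-methoxy-5-oxopentanoic acid | COC(=O)C[C@@H](CC(=O)O)C(C)(C)C(=O)SCC
F9 | step 14 | seco acid from 14 (C1 carboxylic acid) | C=C(C)[C@@H](COCc1ccccc1)[C@@H](CC(=O)O)C(C)(C)[C@H](O)[C@@H](OCOC)C=C
F10 | step 14 | C7 triethylsilyl ether of F9 | C=C(C)[C@@H](COCc1ccccc1)[C@@H](CC(=O)O)C(C)(C)[C@H](O[Si](CC)(CC)CC)[C@@H](OCOC)C=C
F11 | step 14 | C8 alcohol from F10 | C=C(C)[C@@H](COCc1ccccc1)[C@@H](CC(=O)O)C(C)(C)[C@H](O[Si](CC)(CC)CC)[C@@H](O)C=C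
F12 | step 14 | monocyclic seven-membered lactone (O8 to C1) with C8 vinyl and C4 isopropenyl arms | C=C[C@@H]1OC(=O)C[C@H]([C@H](COCc2ccccc2)C(C)=C)C(C)(C)[C@@H]1O[Si](CC)(CC)CC
F13 | step 14 | 9-O-triethylsilyl ether of 19 | CC[Si](CC)(CC)O[C@@H]1[C@@H]2C=C(C)[C@@H](COCc3ccccc3)[C@@H](CC(=O)O2)C1(C)C
F14 | step 21 | C3 p-toluenesulfonate of 27 | O[C@@H]1C[C@H]2OC(C)(O)[C@H]3[C@H]([C@H](COS(=O)(=O)c4ccc(C)cc4)[C@@]23C)C1(C)C
F15 | step 21 | 7,9-dihydroxy tricyclic ketone without C3 methyl (saturated ring B) | O[C@@H]1C[C@@H](O)[C@]2(C)[C@@H]3[C@@H]([C@H]2C(=O)CC3)C1(C)C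
F16 | step 21 | C1 trimethylsilyl enol ether (C1=C2) and 7,9-bis(trimethylsilyl) ether of F15 | C[Si](C)(C)O[C@@H]1C[C@@H](O[Si](C)(C)C)[C@]2(C)[C@@H]3[C@@H]([C@H]2C(O[Si](C)(C)C)=CC3)C1(C)C
F17 | step 23 | 7,9-bis{2-[bis(2,2,2-trifluoroethoxy)phosphoryl]propanoate} of 33 | CC(P(=O)(OCC(F)(F)F)OCC(F)(F)F)C(=O)O[C@@H]1C[C@@H](OC(=O)C(C)P(=O)(OCC(F)(F)F)OCC(F)(F)F)[C@]2(C)[C@@H]3[C@@H]([C@H]2C(=O)C[C@H]3C)C1(C)C
A1 | alternative 1 | cage enone: C7 ketone, C8=C9, C1 dioxolane, no C3 methyl | O=C1C=C[C@]2(C)[C@@H]3[C@@H]([C@H]2C4(OCCO4)CC3)C1(C)C
A2 | alternative 1 | ring-B-bridged bicyclobutane (central bond C5–C10, C10 methyl, C1 dioxolane) | C[C@@]12[C@H]3CCC4(OCCO4)[C@@H]1[C@@H]23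
A3 | alternative 1 | 4-bromo-4-methylpent-1-yn-3-one | CC(C)(Br)C(=O)C#C
A4 | alternative 2 | C7 angelate C9 alcohol of the C1 dioxolane core | C/C=C(/C)C(=O)O[C@@H]1C[C@@H](O)[C@]2(C)[C@@H]3[C@@H]([C@H]2C4(OCCO4)C[C@H]3C)C1(C)C
A5 | alternative 2 | seco keto aldehyde: C10 acetyl, C6 formyl, rings A and B as C1 dioxolane | CC(=O)[C@]1(C)[C@@H]2[C@@H]([C@H]1C3(OCCO3)C[C@H]2C)C(C)(C)C=O
A6 | alternative 2 | (Z)-2-methylbut-2-enal | C/C=C(/C)C=O
A7 | alternative 3 | 7,9-bis(tert-butyldimethylsilyloxy)longipinan-1-one | CC(C)(C)[Si](C)(C)O[C@@H]1C[C@@H](O[Si](C)(C)C(C)(C)C)[C@]2(C)[C@@H]3[C@@H]([C@H]2C(=O)C[C@H]3C)C1(C)C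
A8 | alternative 3 | ring-C-fused bicyclobutane (central bond C4–C11) with 2-methyl-4-oxobutanoic acid chain on C11 | CC(CC(=O)[C@@]12[C@H]3C(C)(C)[C@H](O[Si](C)(C)C(C)(C)C)C[C@@H](O[Si](C)(C)C(C)(C)C)[C@]1(C)[C@@H]23)C(=O)O
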